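**Retrosynthetic overview**
1. Target 18 is two 7-methoxy-2,2-dimethyl-2H-chromenes: benzene ring A with pyran ring C on the CH=CH end, benzene ring B with pyran ring D on the CH(CH3) end. Both pyran rings are cut at C2–C3 with O1–C2 kept, which gives tetraene 15, where each arene carries an O-isopropenyl ether and an ortho vinyl group.
2. Enabling feature: in rings C and D, C2 is an acetone-level gem-dimethyl carbon on O1 (a latent oxocarbenium ion). C4 sits on C4a, para to the C7 methoxy group and next to O1-bearing C8a, so the vinyl terminus C3 is a strong π-nucleophile and the C4 cation formed on attack is well stabilised.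
3. 15 comes from bis(acetoxy aldehyde) 14 by fourfold Tebbe methylenation; 14 comes from bisphenol 12 by twofold ortho-formylation and acetylation.
4. The C6–CH=CH–CH(CH3)–C6 link and the (S) centre come from [Rh(OH)((R)-BINAP)]2-catalysed 1,4-addition of boronic acid 4 to enone 8, then reduction and dehydration; 4 and 8 both derive from 4-bromo-3-methoxyphenol.
5. Ring order: benzene rings A and B are bought; pyran rings C and D are closed last, together, in the key step.

Key step: step 12

Assumption: the facial sense of the [Rh(OH)((R)-BINAP)]2-catalysed addition to (E)-enone 8 is taken to follow that known for (E)-crotonyl acceptors, so (R)-BINAP is specified for the (S) centre; if the sense proves opposite, (S)-BINAP is used and nothing else changes.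

**Route**

Step 1
Reactants: 1 4-bromo-3-methoxyphenol
Product: 2 (4-bromo-3-methoxyphenoxy)triisopropylsilane
Conditions: TIPSCl, imidazole, DMF, rt
Reagents that add atoms: chlorotriisopropylsilane (TIPSCl), CC(C)[Si](Cl)(C(C)C)C(C)C
Why: Silyl ether protection of a phenol; the bulky triisopropylsilyl ether should survive the organometallic, aqueous rhodium, hydride and dehydration steps that follow.

Step 2
Reactants: 2 (4-bromo-3-methoxyphenoxy)triisopropylsilane
Product: 4 [2-methoxy-4-(triisopropylsilyloxy)phenyl]boronic acid, via aryllithium 3 (not isolated)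
Conditions: n-BuLi, THF, −78 °C; B(OiPr)3, −78 °C to rt; 1 M HCl (aq), 0 °C
Reagents that add atoms: triisopropyl borate, CC(C)OB(OC(C)C)OC(C)C; water, O
Why: Bromine–lithium exchange followed by borylation of the aryllithium and hydrolysis of the borate should give the boronic acid with the silyl ether untouched.

Step 3
Reactants: 2 (4-bromo-3-methoxyphenoxy)triisopropylsilane; 5 (E)-but-2-enal
Product: 7 (E)-1-[2-methoxy-4-(triisopropylsilyloxy)phenyl]but-2-en-1-ol (racemic), via arylmagnesium bromide 6 (not isolated)
Conditions: Mg turnings, I2 (cat.), THF, 45 °C; then 5, −20 °C; H2O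
Reagents that add atoms: none
Why: Grignard addition, in which the arylmagnesium bromide formed by magnesium insertion into the C–Br bond should add 1,2 to the aldehyde carbonyl of the enal; the racemic carbinol centre is removed by oxidation in the next step, so the alcohol is used crude.

Step 4
Reactants: 7 (E)-1-[2-methoxy-4-(triisopropylsilyloxy)phenyl]but-2-en-1-ol
Product: 8 (E)-1-[2-methoxy-4-(triisopropylsilyloxy)phenyl]but-2-en-1-one
Conditions: MnO2 (activated, excess), CH2Cl2, rt
Reagents that add atoms: none
Why: MnO2 oxidation is selective for benzylic/allylic alcohols and, being neutral, should spare the acid-labile carbinol from ionisation and keep the (E) alkene.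

Step 5
Reactants: 8 (E)-1-[2-methoxy-4-(triisopropylsilyloxy)phenyl]but-2-en-1-one; 4 [2-methoxy-4-(triisopropylsilyloxy)phenyl]boronic acid
Product: 9 (3S)-1,3-bis[2-methoxy-4-(triisopropylsilyloxy)phenyl]butan-1-one
Conditions: [Rh(OH)((R)-BINAP)]2 (3 mol % Rh), 4 (2.5 equiv), 1,4-dioxane/H2O 10:1, 40 °C
Reagents that add atoms: none
Why: Hayashi–Miyaura asymmetric conjugate addition, in which the aryl group passes from boron to monovalent rhodium, the (E)-enone inserts into the aryl–rhodium bond on the face selected by (R)-BINAP to set the (S) benzylic centre, and water releases the ketone from the oxa-π-allyl rhodium species.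

Step 6
Reactants: 9 (3S)-1,3-bis[2-methoxy-4-(triisopropylsilyloxy)phenyl]butan-1-one
Product: 10 (3S)-1,3-bis[2-methoxy-4-(triisopropylsilyloxy)phenyl]butan-1-ol (both C1 epimers)
Conditions: NaBH4, MeOH/THF, 0 °C
Reagents that add atoms: none
Why: Borohydride reduction of an aryl ketone; the new carbinol centre is not controlled because it is removed in the next step, and the C3 centre is not enolisable.

Step 7
Reactants: 10 (3S)-1,3-bis[2-methoxy-4-(triisopropylsilyloxy)phenyl]butan-1-ol
Product: 11 (1E,3S)-1,3-bis[2-methoxy-4-(triisopropylsilyloxy)phenyl]but-1-ene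
Conditions: Burgess reagent (MeO2C–N(−)–SO2–N(+)Et3), toluene, 60 °C
Reagents that add atoms: none
Why: Burgess dehydration through the sulfamate ester under neutral conditions, where the only β-hydrogens are on C2 so elimination can only give the aryl-conjugated alkene, expected as the (E) isomer, without touching the C3 centre.

Step 8
Reactants: 11 (1E,3S)-1,3-bis[2-methoxy-4-(triisopropylsilyloxy)phenyl]but-1-ene
Product: 12 4,4'-[(1E,3S)-but-1-ene-1,3-diyl]bis(3-methoxyphenol)
Conditions: TBAF, AcOH, THF, 0 °C to rt
Reagents that add atoms: none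
Why: Fluoride cleavage of aryl silyl ethers driven by the Si–F bond, buffered with acetic acid so that the electron-rich phenoxides are not left exposed.

Step 9
Reactants: 12 4,4'-[(1E,3S)-but-1-ene-1,3-diyl]bis(3-methoxyphenol)
Product: 13 5,5'-[(1E,3S)-but-1-ene-1,3-diyl]bis(2-hydroxy-4-methoxybenzaldehyde)
Conditions: MgCl2, Et3N, (CH2O)n, MeCN, 80 °C; 1 M HCl work-up
Reagents that add atoms: paraformaldehyde (as formaldehyde), C=O
Why: Casnati–Skattebøl ortho-formylation, in which the magnesium phenoxide delivers formaldehyde to an ortho carbon and a second formaldehyde takes up the hydride; of the two ortho positions the one para to the methoxy group, not flanked by two oxygens, should react, as is general for 3-alkoxyphenols.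

Step 10
Reactants: 13 5,5'-[(1E,3S)-but-1-ene-1,3-diyl]bis(2-hydroxy-4-methoxybenzaldehyde)
Product: 14 (1E,3S)-1,3-bis(4-acetoxy-5-formyl-2-methoxyphenyl)but-1-ene
Conditions: Ac2O, pyridine, DMAP (cat.), CH2Cl2, 0 °C to rt
Reagents that add atoms: acetic anhydride, CC(=O)OC(C)=O
Why: Base-mediated O-acetylation of the phenols, which installs the ester carbonyl carbons that become C2 of pyran rings C and D.

Step 11
Reactants: 14 (1E,3S)-1,3-bis(4-acetoxy-5-formyl-2-methoxyphenyl)but-1-ene
Product: 15 (1E,3S)-1,3-bis[2-methoxy-4-(prop-1-en-2-yloxy)-5-vinylphenyl]but-1-ene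
Conditions: Cp2Ti(μ-Cl)(μ-CH2)AlMe2 (6 equiv), pyridine (cat.), THF/toluene, −40 °C to rt; aq. NaOH; filtration through basic Al2O3
Reagents that add atoms: Tebbe reagent Cp2Ti(μ-Cl)(μ-CH2)AlMe2, C[Al-]1(C)C[Ti](C2C=CC=C2)(C2C=CC=C2)[Cl+]1
Why: Tebbe methylenation, in which the titanium methylidene should convert both aldehydes into vinyl groups and both aryl acetates into isopropenyl ethers through oxatitanacyclobutanes, driven by Ti=O formation and non-basic enough to leave the stereocentre alone.

Step 12
Reactants: 15 (1E,3S)-1,3-bis[2-methoxy-4-(prop-1-en-2-yloxy)-5-vinylphenyl]but-1-ene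
Product: 18 7-methoxy-6-[(1E,3S)-3-(7-methoxy-2,2-dimethyl-2H-chromen-6-yl)but-1-en-1-yl]-2,2-dimethyl-2H-chromene (target), via ring C mono-chromene 16 (not isolated), via ring D mono-chromene 17 (not isolated)
Conditions: (PhO)2P(O)OH (10 mol %), 4 Å MS, CH2Cl2 (0.005 M), −20 °C to rt; Et3N quench
Reagents that add atoms: none
Why: Proposed new method: the phosphoric acid should protonate each 2-aryloxypropene at its CH2 terminus to give the aryl oxocarbenium ion at C2 (O1=C2 bearing two methyl groups), the ortho vinyl group then adds through its terminal carbon C3 to C2, and the C4 cation so formed, benzylic and stabilised by the para C7 methoxy group and by O1 on C8a, loses a C3 proton to the phosphate, which gives the C3=C4 alkene of the 2H-chromene and returns the acid. The closest known reaction types are the Prins cyclization of oxocarbenium ions onto alkenes (including vinylsilane-terminated closures to 3,6-dihydro-2H-pyrans, which form the same C2–C3 bond) and the acid-mediated (5+1) condensation of 2-alkenylphenols or 2-alkenylanilines with ketones; what is new is the isolated aryl isopropenyl ether as oxocarbenium source, which makes the step a cycloisomerisation of a 1,6-diene, and its twofold use in one molecule. Each pyran ring (C and D) closes by its C2–C3 bond in a 6-endo-trig attack of the C3=C4 alkene on the oxocarbenium carbon, equally viewed as a cationic 6π electrocyclisation of the C2=O1/C8a=C4a/C4=C3 array, whereas a five-membered closure would need attack through C4 and a primary cation and is not expected. No new stereocentre forms, and the (S) centre is a spectator as long as the internal alkene is not protonated. The step needs protonation of the two enol ethers in preference to the three styrene-type alkenes and the chromene products, which the far higher carbon basicity of an enol ether, the weak acid and the low temperature should secure, while high dilution disfavours intermolecular cation–styrene coupling and the sieves keep out water that would hydrolyse the enol ethers.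

**Compound list**
1 | 4-bromo-3-methoxyphenol | COc1cc(O)ccc1Br | starting material
2 | (4-bromo-3-methoxyphenoxy)triisopropylsilane | COc1cc(O[Si](C(C)C)(C(C)C)C(C)C)ccc1Br | intermediate
3 | [2-methoxy-4-(triisopropylsilyloxy)phenyl]lithium | COc1cc(O[Si](C(C)C)(C(C)C)C(C)C)ccc1[Li] | intermediate (not isolated)
4 | [2-methoxy-4-(triisopropylsilyloxy)phenyl]boronic acid | COc1cc(O[Si](C(C)C)(C(C)C)C(C)C)ccc1B(O)O | intermediate
5 | (E)-but-2-enal (crotonaldehyde) | C/C=C/C=O | starting material
6 | bromo[2-methoxy-4-(triisopropylsilyloxy)phenyl]magnesium | COc1cc(O[Si](C(C)C)(C(C)C)C(C)C)ccc1[Mg]Br | intermediate (not isolated)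
7 | (E)-1-[2-methoxy-4-(triisopropylsilyloxy)phenyl]but-2-en-1-ol (racemic) | COc1cc(O[Si](C(C)C)(C(C)C)C(C)C)ccc1C(O)/C=C/C | intermediate
8 | (E)-1-[2-methoxy-4-(triisopropylsilyloxy)phenyl]but-2-en-1-one | COc1cc(O[Si](C(C)C)(C(C)C)C(C)C)ccc1C(=O)/C=C/C | intermediate
9 | (3S)-1,3-bis[2-methoxy-4-(triisopropylsilyloxy)phenyl]butan-1-one | COc1cc(O[Si](C(C)C)(C(C)C)C(C)C)ccc1C(=O)C[C@H](C)c1ccc(O[Si](C(C)C)(C(C)C)C(C)C)cc1OC | intermediate
10 | (3S)-1,3-bis[2-methoxy-4-(triisopropylsilyloxy)phenyl]butan-1-ol (both C1 epimers) | COc1cc(O[Si](C(C)C)(C(C)C)C(C)C)ccc1C(O)C[C@H](C)c1ccc(O[Si](C(C)C)(C(C)C)C(C)C)cc1OC | intermediate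
11 | (1E,3S)-1,3-bis[2-methoxy-4-(triisopropylsilyloxy)phenyl]but-1-ene | COc1cc(O[Si](C(C)C)(C(C)C)C(C)C)ccc1/C=C/[C@H](C)c1ccc(O[Si](C(C)C)(C(C)C)C(C)C)cc1OC | intermediate
12 | 4,4'-[(1E,3S)-but-1-ene-1,3-diyl]bis(3-methoxyphenol) | COc1cc(O)ccc1/C=C/[C@H](C)c1ccc(O)cc1OC | intermediate
13 | 5,5'-[(1E,3S)-but-1-ene-1,3-diyl]bis(2-hydroxy-4-methoxybenzaldehyde) | COc1cc(O)c(C=O)cc1/C=C/[C@H](C)c1cc(C=O)c(O)cc1OC | intermediate
14 | (1E,3S)-1,3-bis(4-acetoxy-5-formyl-2-methoxyphenyl)but-1-ene | COc1cc(OC(C)=O)c(C=O)cc1/C=C/[C@H](C)c1cc(C=O)c(OC(C)=O)cc1OC | intermediate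
15 | (1E,3S)-1,3-bis[2-methoxy-4-(prop-1-en-2-yloxy)-5-vinylphenyl]but-1-ene | COc1cc(OC(C)=C)c(C=C)cc1/C=C/[C@H](C)c1cc(C=C)c(OC(C)=C)cc1OC | intermediate
16 | 7-methoxy-6-{(1E,3S)-3-[2-methoxy-4-(prop-1-en-2-yloxy)-5-vinylphenyl]but-1-en-1-yl}-2,2-dimethyl-2H-chromene (ring C closed) | COc1cc2c(cc1/C=C/[C@H](C)c1cc(C=C)c(OC(C)=C)cc1OC)C=CC(C)(C)O2 | intermediate (not isolated)
17 | 7-methoxy-6-{(2S,3E)-4-[2-methoxy-4-(prop-1-en-2-yloxy)-5-vinylphenyl]but-3-en-2-yl}-2,2-dimethyl-2H-chromene (ring D closed) | COc1cc(OC(C)=C)c(C=C)cc1/C=C/[C@H](C)c1cc2c(cc1OC)OC(C)(C)C=C2 | intermediate (not isolated)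
18 | 7-methoxy-6-[(1E,3S)-3-(7-methoxy-2,2-dimethyl-2H-chromen-6-yl)but-1-en-1-yl]-2,2-dimethyl-2H-chromene | COc1cc2c(cc1/C=C/[C@H](C)c1cc3c(cc1OC)OC(C)(C)C=C3)C=CC(C)(C)O2 | target

**Step count and risks**
Total steps: 12. Longest linear sequence: 11 steps (steps 1, 3, 4, 5, 6, 7, 8, 9, 10, 11, 12); step 2 is the side branch.

Steps most likely to fail:

Step 12 (the step under the "Proposed new method:" label). What may go wrong: protonation of the styrene-type alkenes competing with that of the enol ethers, leading to cationic oligomerisation; hydrolysis of the enol ethers by adventitious water; closure of only one ring; or protonation of the internal alkene with erosion of the stereocentre. The fallback uses known chemistry, sets out from bisphenol 12 and comes back at target 18. Both phenols of 12 are alkylated with 3-chloro-3-methylbut-1-yne (DBU, CuCl2 cat., MeCN, 0 °C) to give the bis(1,1-dimethylpropargyl) ether (1E,3S)-1,3-bis[2-methoxy-4-(2-methylbut-3-yn-2-yloxy)phenyl]but-1-ene F1. Heating F1 in N,N-diethylaniline at 180 °C should bring about, on each ring, aromatic propargyl Claisen rearrangement to the free ortho position para to the methoxy group, 1,5-hydrogen shift and oxa-6π electrocyclisation, giving 18 directly. This fallback forms O1–C2 last in each pyran ring and does not pass through 13, 14 or 15.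

Step 11. What may go wrong: incomplete methylenation of the less reactive aryl acetates beside the fast aldehyde methylenation, or aluminium-induced loss of acetyl groups or ionisation of the enol ether products during reaction and work-up. The fallback sets out from bis(salicylaldehyde) 13 and comes back at tetraene 15. Twofold Wittig methylenation of 13 with excess Ph3P=CH2 (from Ph3PCH3Br and KOtBu, THF, 0 °C to rt; the phenoxides are tolerated) should give the bis(2-vinylphenol) 4,4'-[(1E,3S)-but-1-ene-1,3-diyl]bis(5-methoxy-2-vinylphenol) F2. Copper-catalysed O-alkenylation of F2 with 2-bromopropene (CuI, N,N-dimethylglycine, Cs2CO3, 1,4-dioxane, 80 °C, sealed tube) then installs the two isopropenyl ethers under basic conditions and gives 15.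

Step 5. What may go wrong: protodeboronation of the electron-rich ortho-methoxy arylboronic acid outrunning transmetalation, or insufficient facial selectivity with this ortho-substituted pair. The fallback is auxiliary-controlled, sets out from aryl bromide 2 and comes back at ketone 9. Bromide 2 is converted into arylmagnesium bromide 6 (Mg, THF, as in step 3) and added with CuBr·SMe2 (THF/Me2S, −40 °C) to (4R)-3-[(E)-but-2-enoyl]-4-phenyloxazolidin-2-one. Attack on the chelated s-cis imide from the face away from the phenyl group should give (4R)-3-{(3S)-3-[2-methoxy-4-(triisopropylsilyloxy)phenyl]butanoyl}-4-phenyloxazolidin-2-one F3. Aminolysis with MeNH(OMe)·HCl/AlMe3 (CH2Cl2, 0 °C to rt) releases the auxiliary and gives the Weinreb amide (3S)-N-methoxy-3-[2-methoxy-4-(triisopropylsilyloxy)phenyl]-N-methylbutanamide F4. Addition of aryllithium 3 (from 2 and n-BuLi, THF, −78 °C) to F4 then gives 9, so steps 2, 3 and 4 are no longer needed.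

**Further compounds**
F1 | step 12 | (1E,3S)-1,3-bis[2-methoxy-4-(2-methylbut-3-yn-2-yloxy)phenyl]but-1-ene | COc1cc(OC(C)(C)C#C)ccc1/C=C/[C@H](C)c1ccc(OC(C)(C)C#C)cc1OC
F2 | step 11 | 4,4'-[(1E,3S)-but-1-ene-1,3-diyl]bis(5-methoxy-2-vinylphenol) | COc1cc(O)c(C=C)cc1/C=C/[C@H](C)c1cc(C=C)c(O)cc1OC
F3 | step 5 | (4R)-3-{(3S)-3-[2-methoxy-4-(triisopropylsilyloxy)phenyl]butanoyl}-4-phenyloxazolidin-2-one | O=C(C[C@H](C)c1ccc(O[Si](C(C)C)(C(C)C)C(C)C)cc1OC)N1[C@H](c2ccccc2)COC1=O
F4 | step 5 | (3S)-N-methoxy-3-[2-methoxy-4-(triisopropylsilyloxy)phenyl]-N-methylbutanamide | CON(C)C(=O)C[C@H](C)c1ccc(O[Si](C(C)C)(C(C)C)C(C)C)cc1OC
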